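The cyclobutane ring is cut at C2–C3 and C1–C4 (C1 carbinol carbon bearing oxygen and aryl, C2 the gem-dimethyl carbon, C3 and C4 the methylenes). This pattern is that of a silyl enol ether of an aryl isopropyl ketone (C1, C2) joined to an acrylate (C3, C4). A chiral Lewis acid [2+2] cycloaddition of the tert-butyldimethylsilyl enol ether 11, whose aryl group is the tetramethyl-protected naphthazarin, with 2,2,2-trifluoroethyl acrylate should build the ring, the protected tertiary carbinol C1 in (R) form and quaternary C2 in one operation. The carboxyl left on C4 is then removed, the angelate attached and the naphthazarin unmasked last.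

Key step: step 6

Assumption (tautomers): the two naphthazarin tautomers (side chain on the quinoid or on the benzenoid ring) interconvert rapidly, so the target is one compound and is drawn with the side chain on the quinone ring.

Assumption (catalyst sense): the sense of induction in step 6 cannot be calibrated on a close analogue; the route is written with the catalyst from α,α-diphenylprolinol, defined as the enantiomer that gives 13, and a first run, read out at alcohol 17, shows which one that is.

Ring atoms C1–C4 are numbered as in the target throughout the text; the systematic names of 13–15 use their own locants.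

Step 1
Reactants: 1 naphthazarin
Product: 3 1,4,5,8-tetramethoxynaphthalene, via leuco tetrol 2 (not isolated)
Conditions: Na2S2O4, NaOH, Me2SO4, n-Bu4NBr, THF/H2O, rt, under N2
Reagents that add atoms: dimethyl sulfate, COS(=O)(=O)OC
Why: Na2S2O4 reduces the quinone to the leuco tetrol and its phenoxides are O-methylated under phase transfer before re-oxidation can occur (one-pot reductive methylation, Williamson ether synthesis).

Step 2
Reactants: 3 1,4,5,8-tetramethoxynaphthalene
Product: 4 2-bromo-1,4,5,8-tetramethoxynaphthalene
Conditions: N-bromosuccinimide (1 equiv), CH2Cl2, rt, dark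
Reagents that add atoms: N-bromosuccinimide, O=C1CCC(=O)N1Br
Why: Electrophilic aromatic bromination of the electron-rich arene, whose four free positions are equivalent, should stop at the monobromide because the first bromine deactivates its ring and only one equivalent of reagent is used.

Step 3
Reactants: 5 isobutyryl chloride
Product: 6 N-methoxy-N,2-dimethylpropanamide
Conditions: MeNHOMe·HCl, Et3N, CH2Cl2, 0 °C to rt
Reagents that add atoms: N,O-dimethylhydroxylamine hydrochloride, CNOC.Cl
Why: N-Acylation of the hydroxylamine by the acid chloride (Schotten–Baumann-type amide formation) gives the Weinreb amide.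

Step 4
Reactants: 4 2-bromo-1,4,5,8-tetramethoxynaphthalene; 6 N-methoxy-N,2-dimethylpropanamide
Product: 9 2-methyl-1-(1,4,5,8-tetramethoxynaphthalen-2-yl)propan-1-one, via aryllithium 7 (not isolated), via tetrahedral lithium adduct 8 (not isolated)
Conditions: n-BuLi, THF, −78 °C; then 6, −78 to 0 °C; then H2O
Reagents that add atoms: none
Why: Bromine–lithium exchange gives the aryllithium, which adds once to the amide because the chelated tetrahedral adduct survives until the aqueous quench (Weinreb ketone synthesis).

Step 5
Reactants: 9 2-methyl-1-(1,4,5,8-tetramethoxynaphthalen-2-yl)propan-1-one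
Product: 11 tert-butyl(dimethyl){[2-methyl-1-(1,4,5,8-tetramethoxynaphthalen-2-yl)prop-1-en-1-yl]oxy}silane, via potassium enolate 10 (not isolated)
Conditions: KN(SiMe3)2, THF, −78 °C; then t-BuMe2SiCl, −78 °C to rt
Reagents that add atoms: tert-butyl(chloro)dimethylsilane, CC(C)(C)[Si](C)(C)Cl
Why: KN(SiMe3)2 removes the only α-hydrogen and the silyl chloride traps the potassium enolate on oxygen (enolate O-silylation); the two methyl groups on the terminal carbon are identical, so the enol ether has no E/Z isomers.

Step 6
Reactants: 11 tert-butyl(dimethyl){[2-methyl-1-(1,4,5,8-tetramethoxynaphthalen-2-yl)prop-1-en-1-yl]oxy}silane; 12 2,2,2-trifluoroethyl acrylate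
Product: 13 2,2,2-trifluoroethyl (1S,2R)-2-{[tert-butyl(dimethyl)silyl]oxy}-3,3-dimethyl-2-(1,4,5,8-tetramethoxynaphthalen-2-yl)cyclobutane-1-carboxylate (ester trans to the silyloxy group)
Conditions: 1-(2-methylphenyl)-3,3-diphenyltetrahydro-1H,3H-pyrrolo[1,2-c][1,3,2]oxazaborole (20 mol%, used as whichever enantiomer delivers the (1S,2R) ester), AlBr3 (16 mol%), 12 (2 equiv), CH2Cl2, −78 °C; Et3N at −78 °C, then aq. NaHCO3; chromatography on Et3N-deactivated silica with removal of any minor diastereomer
Reagents that add atoms: none
Why: Proposed new method: the oxazaborolidine–AlBr3 Lewis acid binds the acrylate carbonyl, the enol ether attacks the β-carbon through its dimethyl-bearing carbon (Mukaiyama–Michael addition, C2–C3 bond, no stereocentre) and the catalyst-bound ester enolate then closes on the silyloxocarbenium carbon in an intramolecular aldol-type step (C1–C4 bond). The closest known reaction type is the stepwise Lewis acid [2+2] cycloaddition of silyl enol ethers with acrylates, including its enantioselective variant with this catalyst on cyclic enol ethers; an acyclic, fully substituted aryl enol ether, in which both stereocentres arise only in the closure, has not been shown. The cyclobutane closes in a 4-exo-trig mode (enolate carbon onto the exocyclic C=O+ bond), helped by the gem-dimethyl group (Thorpe–Ingold effect) and by the ortho-methoxy aryl group, which keeps the cation alive long enough. The ester-bearing C4 is set by the enolate face that the bound catalyst leaves open, and C1 by the relative orientation in the closure, in which the bulky silyloxy group is expected to turn away from the ester so that the two end trans. Because C4 is later removed, the configuration at C1 depends on both the facial and the relative selectivity, so a minor diastereomer must be separated at this stage; the tert-butyldimethylsilyl group slows silyl transfer to the open-chain Michael product, and the amine quench at −78 °C prevents Lewis acid reopening of the donor–acceptor cyclobutane.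

Step 7
Reactants: 13 2,2,2-trifluoroethyl (1S,2R)-2-{[tert-butyl(dimethyl)silyl]oxy}-3,3-dimethyl-2-(1,4,5,8-tetramethoxynaphthalen-2-yl)cyclobutane-1-carboxylate
Product: 14 (1S,2R)-2-{[tert-butyl(dimethyl)silyl]oxy}-3,3-dimethyl-2-(1,4,5,8-tetramethoxynaphthalen-2-yl)cyclobutane-1-carboxylic acid
Conditions: LiOH, THF/H2O, 0 °C to rt; then 1 M HCl to pH 4 at 0 °C
Reagents that add atoms: lithium hydroxide, [Li+].[OH-]
Why: Saponification of the activated trifluoroethyl ester is fast, the silyl ether on the carbinol oxygen blocks retro-aldol opening of the ring, and epimerisation at the ester carbon would be harmless because that centre is removed in step 9.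

Step 8
Reactants: 14 (1S,2R)-2-{[tert-butyl(dimethyl)silyl]oxy}-3,3-dimethyl-2-(1,4,5,8-tetramethoxynaphthalen-2-yl)cyclobutane-1-carboxylic acid
Product: 15 1,3-dioxoisoindolin-2-yl (1S,2R)-2-{[tert-butyl(dimethyl)silyl]oxy}-3,3-dimethyl-2-(1,4,5,8-tetramethoxynaphthalen-2-yl)cyclobutane-1-carboxylate
Conditions: N-hydroxyphthalimide, N,N′-diisopropylcarbodiimide, 4-(dimethylamino)pyridine (10 mol%), CH2Cl2, rt
Reagents that add atoms: N-hydroxyphthalimide, O=C1c2ccccc2C(=O)N1O
Why: Carbodiimide coupling (Steglich-type esterification) turns the acid into a redox-active N-acyloxyphthalimide that can be purified and crystallised.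

Step 9
Reactants: 15 1,3-dioxoisoindolin-2-yl (1S,2R)-2-{[tert-butyl(dimethyl)silyl]oxy}-3,3-dimethyl-2-(1,4,5,8-tetramethoxynaphthalen-2-yl)cyclobutane-1-carboxylate
Product: 16 tert-butyl{[(1R)-2,2-dimethyl-1-(1,4,5,8-tetramethoxynaphthalen-2-yl)cyclobutyl]oxy}dimethylsilane
Conditions: Ru(bpy)3Cl2 (1 mol%), diethyl 2,6-dimethyl-1,4-dihydropyridine-3,5-dicarboxylate (Hantzsch ester), t-BuSH, DMF, blue LEDs, rt
Reagents that add atoms: none
Why: Photoredox single-electron reduction of the N-acyloxyphthalimide releases CO2 and a secondary cyclobutyl radical, which takes a hydrogen atom from the thiol much faster than a cyclobutyl radical opens (reductive radical decarboxylation of the Barton type), so the ester stereocentre disappears while the carbinol centre is untouched.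

Step 10
Reactants: 16 tert-butyl{[(1R)-2,2-dimethyl-1-(1,4,5,8-tetramethoxynaphthalen-2-yl)cyclobutyl]oxy}dimethylsilane
Product: 17 (1R)-2,2-dimethyl-1-(1,4,5,8-tetramethoxynaphthalen-2-yl)cyclobutan-1-ol
Conditions: n-Bu4NF, THF, rt to 50 °C; then H2O
Reagents that add atoms: none
Why: Fluoride-induced cleavage of the silyl ether works under basic conditions, which spare the acid-sensitive, electron-rich tertiary benzylic carbinol.

Step 11
Reactants: 17 (1R)-2,2-dimethyl-1-(1,4,5,8-tetramethoxynaphthalen-2-yl)cyclobutan-1-ol; 18 angelic acid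
Product: 21 (1R)-2,2-dimethyl-1-(1,4,5,8-tetramethoxynaphthalen-2-yl)cyclobutyl (2Z)-2-methylbut-2-enoate, via angelic mixed anhydride 19 (not isolated), via lithium alkoxide 20 (not isolated)
Conditions: 18, 2,4,6-trichlorobenzoyl chloride, Et3N, toluene, rt, filtered (gives 19); 17, n-BuLi, THF, −78 °C (gives 20); then 19, −78 to 0 °C
Reagents that add atoms: none
Why: The hindered tertiary alcohol is acylated as its lithium alkoxide by the Yamaguchi-type mixed anhydride, in which the two ortho chlorines shield the aroyl carbonyl and direct attack to the angeloyl carbonyl; low temperature and the absence of a nucleophilic amine catalyst should keep the (Z) double bond from isomerising, and the ester now protects the cyclobutanol from oxidative ring opening in step 12.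

Step 12
Reactants: 21 (1R)-2,2-dimethyl-1-(1,4,5,8-tetramethoxynaphthalen-2-yl)cyclobutyl (2Z)-2-methylbut-2-enoate
Product: 22 (1R)-1-(5,8-dimethoxy-1,4-dioxo-1,4-dihydronaphthalen-2-yl)-2,2-dimethylcyclobutyl (2Z)-2-methylbut-2-enoate
Conditions: (NH4)2Ce(NO3)6, MeCN/H2O, 0 °C
Reagents that add atoms: water, O
Why: (NH4)2Ce(NO3)6 (tetravalent cerium) oxidises a para-dimethoxy ring through its radical cation to the quinone, water supplying the carbonyl oxygens (oxidative demethylation); the ring that carries the side chain is expected to react, as is usual for 1-acyloxyalkyl substituents, because the methoxy group flanked by the quaternary side chain is twisted and that ring is relieved of strain on becoming a quinone, and oxidation of the unsubstituted ring instead would not change the outcome of step 13, since the naphthazarin tautomers interconvert.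

Step 13
Reactants: 22 (1R)-1-(5,8-dimethoxy-1,4-dioxo-1,4-dihydronaphthalen-2-yl)-2,2-dimethylcyclobutyl (2Z)-2-methylbut-2-enoate
Product: 23 (1R)-1-(5,8-dihydroxy-1,4-dioxo-1,4-dihydronaphthalen-2-yl)-2,2-dimethylcyclobutyl (2Z)-2-methylbut-2-enoate
Conditions: BCl3, CH2Cl2, −78 to −20 °C; then H2O
Reagents that add atoms: none
Why: BCl3 chelates each quinone carbonyl together with its peri methoxy group and cleaves the O–CH3 bond (chelation-assisted Lewis acid ether cleavage), while the tertiary ester next to the electron-poor quinone should resist ionisation at low temperature; the same naphthazarin results whichever ring was oxidised in step 12, because its tautomers interconvert.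

Compound list

1 | naphthazarin (5,8-dihydroxynaphthalene-1,4-dione) | O=C1C=CC(=O)c2c(O)ccc(O)c12 | starting material
2 | naphthalene-1,4,5,8-tetrol (leuco tetrol, present as its sodium salt) | Oc1ccc(O)c2c(O)ccc(O)c12 | intermediate
3 | 1,4,5,8-tetramethoxynaphthalene | COc1ccc(OC)c2c(OC)ccc(OC)c12 | intermediate
4 | 2-bromo-1,4,5,8-tetramethoxynaphthalene | COc1cc(Br)c(OC)c2c(OC)ccc(OC)c12 | intermediate
5 | isobutyryl chloride | CC(C)C(Cl)=O | starting material
6 | N-methoxy-N,2-dimethylpropanamide | CC(C)C(=O)N(C)OC | intermediate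
7 | (1,4,5,8-tetramethoxynaphthalen-2-yl)lithium | [Li]c1cc(OC)c2c(OC)ccc(OC)c2c1OC | intermediate
8 | lithium 1-[methoxy(methyl)amino]-2-methyl-1-(1,4,5,8-tetramethoxynaphthalen-2-yl)propan-1-olate (racemic tetrahedral adduct) | [Li]OC(C(C)C)(N(C)OC)c1cc(OC)c2c(OC)ccc(OC)c2c1OC | intermediate
9 | 2-methyl-1-(1,4,5,8-tetramethoxynaphthalen-2-yl)propan-1-one | CC(C)C(=O)c1cc(OC)c2c(OC)ccc(OC)c2c1OC | intermediate
10 | potassium 2-methyl-1-(1,4,5,8-tetramethoxynaphthalen-2-yl)prop-1-en-1-olate | CC(C)=C(O[K])c1cc(OC)c2c(OC)ccc(OC)c2c1OC | intermediate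
11 | tert-butyl(dimethyl){[2-methyl-1-(1,4,5,8-tetramethoxynaphthalen-2-yl)prop-1-en-1-yl]oxy}silane | CC(C)=C(O[Si](C)(C)C(C)(C)C)c1cc(OC)c2c(OC)ccc(OC)c2c1OC | intermediate
12 | 2,2,2-trifluoroethyl acrylate | C=CC(=O)OCC(F)(F)F | starting material
13 | 2,2,2-trifluoroethyl (1S,2R)-2-{[tert-butyl(dimethyl)silyl]oxy}-3,3-dimethyl-2-(1,4,5,8-tetramethoxynaphthalen-2-yl)cyclobutane-1-carboxylate | CC(C)(C)[Si](C)(C)O[C@]1(c2cc(OC)c3c(OC)ccc(OC)c3c2OC)[C@@H](C(=O)OCC(F)(F)F)CC1(C)C | intermediate
14 | (1S,2R)-2-{[tert-butyl(dimethyl)silyl]oxy}-3,3-dimethyl-2-(1,4,5,8-tetramethoxynaphthalen-2-yl)cyclobutane-1-carboxylic acid | CC(C)(C)[Si](C)(C)O[C@]1(c2cc(OC)c3c(OC)ccc(OC)c3c2OC)[C@@H](C(=O)O)CC1(C)C | intermediate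
15 | 1,3-dioxoisoindolin-2-yl (1S,2R)-2-{[tert-butyl(dimethyl)silyl]oxy}-3,3-dimethyl-2-(1,4,5,8-tetramethoxynaphthalen-2-yl)cyclobutane-1-carboxylate | CC(C)(C)[Si](C)(C)O[C@]1(c2cc(OC)c3c(OC)ccc(OC)c3c2OC)[C@@H](C(=O)ON2C(=O)c3ccccc3C2=O)CC1(C)C | intermediate
16 | tert-butyl{[(1R)-2,2-dimethyl-1-(1,4,5,8-tetramethoxynaphthalen-2-yl)cyclobutyl]oxy}dimethylsilane | CC(C)(C)[Si](C)(C)O[C@]1(c2cc(OC)c3c(OC)ccc(OC)c3c2OC)CCC1(C)C | intermediate
17 | (1R)-2,2-dimethyl-1-(1,4,5,8-tetramethoxynaphthalen-2-yl)cyclobutan-1-ol | O[C@]1(c2cc(OC)c3c(OC)ccc(OC)c3c2OC)CCC1(C)C | intermediate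
18 | angelic acid ((2Z)-2-methylbut-2-enoic acid) | C/C=C(/C)C(=O)O | starting material
19 | (2Z)-2-methylbut-2-enoic 2,4,6-trichlorobenzoic anhydride | C/C=C(/C)C(=O)OC(=O)c1c(Cl)cc(Cl)cc1Cl | intermediate
20 | lithium (1R)-2,2-dimethyl-1-(1,4,5,8-tetramethoxynaphthalen-2-yl)cyclobutan-1-olate | [Li]O[C@]1(c2cc(OC)c3c(OC)ccc(OC)c3c2OC)CCC1(C)C | intermediate
21 | (1R)-2,2-dimethyl-1-(1,4,5,8-tetramethoxynaphthalen-2-yl)cyclobutyl (2Z)-2-methylbut-2-enoate | C/C=C(/C)C(=O)O[C@]1(c2cc(OC)c3c(OC)ccc(OC)c3c2OC)CCC1(C)C | intermediate
22 | (1R)-1-(5,8-dimethoxy-1,4-dioxo-1,4-dihydronaphthalen-2-yl)-2,2-dimethylcyclobutyl (2Z)-2-methylbut-2-enoate | C/C=C(/C)C(=O)O[C@]1(C2=CC(=O)c3c(OC)ccc(OC)c3C2=O)CCC1(C)C | intermediate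
23 | (1R)-1-(5,8-dihydroxy-1,4-dioxo-1,4-dihydronaphthalen-2-yl)-2,2-dimethylcyclobutyl (2Z)-2-methylbut-2-enoate (CNP0326301.1) | C/C=C(/C)C(=O)O[C@]1(C2=CC(=O)c3c(O)ccc(O)c3C2=O)CCC1(C)C | target

Total step count: 13.
Longest linear sequence: 12 steps (steps 1, 2 and 4–13, from naphthazarin 1); step 3 is a one-step side branch.

Steps most likely to fail

1. Step 6 (the new method). Several processes could spoil it:
- The zwitterion may collapse by silyl transfer to the open-chain Michael adduct instead of closing.
- The donor–acceptor cyclobutane may reopen under the Lewis acid.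
- The peri-methoxy groups may sequester the catalyst.
- Facial or relative selectivity in the closure may be poor, which would lower the enantiomeric purity at C1 once C4 is removed.

Fallback (known chemistry, no cycloaddition): the fallback sets out from bromide 4. Bromine–lithium exchange (n-BuLi, THF, −78 °C) gives aryllithium 7, which is added to the known ketone 2,2-dimethylcyclobutan-1-one F1 to give racemic 2,2-dimethyl-1-(1,4,5,8-tetramethoxynaphthalen-2-yl)cyclobutan-1-ol F2. Preparative chromatography on a chiral stationary phase then separates the (1R) alcohol, which is compound 17, from (1S)-2,2-dimethyl-1-(1,4,5,8-tetramethoxynaphthalen-2-yl)cyclobutan-1-ol F3. The route is rejoined at 17 and continues with step 11.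

2. Step 11. Acylation of the congested alkoxide may be incomplete, the alkoxide may deprotonate the anhydride to a vinylketene, and the (Z) double bond may isomerise to the (E) form.

Fallback (the double bond is built after the acylation): the fallback sets out from alcohol 17 as its alkoxide 20. Acylation with 2-[bis(2,2,2-trifluoroethoxy)phosphoryl]propanoyl chloride F4 (from the corresponding acid and oxalyl chloride) should give (1R)-2,2-dimethyl-1-(1,4,5,8-tetramethoxynaphthalen-2-yl)cyclobutyl 2-[bis(2,2,2-trifluoroethoxy)phosphoryl]propanoate F5. Still–Gennari olefination of this ester with acetaldehyde (KN(SiMe3)2, 18-crown-6, THF, −78 °C) should then form the (Z)-2-methylbut-2-enoate and return to the route at 21.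

3. Step 13. The Lewis acid may ionise or cleave the tertiary ester (more easily if step 12 had oxidised the unsubstituted ring, leaving the ester on an electron-rich ring), the second methyl ether may be removed incompletely, and the angelate may isomerise.

Fallback (oxidative instead of Lewis acidic demethylation): the fallback sets out from 22. AgO with HNO3 in dioxane should oxidise the remaining dimethoxy ring to (1R)-2,2-dimethyl-1-(1,4,5,8-tetraoxo-1,4,5,8-tetrahydronaphthalen-2-yl)cyclobutyl (2Z)-2-methylbut-2-enoate F6, the same tetrone whichever ring was oxidised first. Reduction of this tetrone with aqueous Na2S2O4 in the work-up should give the naphthazarin and return to the route at 23.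

Further compounds

F1 | step 6 | 2,2-dimethylcyclobutan-1-one | CC1(C)CCC1=O
F2 | step 6 | racemic 2,2-dimethyl-1-(1,4,5,8-tetramethoxynaphthalen-2-yl)cyclobutan-1-ol | OC1(c2cc(OC)c3c(OC)ccc(OC)c3c2OC)CCC1(C)C
F3 | step 6 | (1S)-2,2-dimethyl-1-(1,4,5,8-tetramethoxynaphthalen-2-yl)cyclobutan-1-ol | O[C@@]1(c2cc(OC)c3c(OC)ccc(OC)c3c2OC)CCC1(C)C
F4 | step 11 | 2-[bis(2,2,2-trifluoroethoxy)phosphoryl]propanoyl chloride (racemic) | CC(C(=O)Cl)P(=O)(OCC(F)(F)F)OCC(F)(F)F
F5 | step 11 | (1R)-2,2-dimethyl-1-(1,4,5,8-tetramethoxynaphthalen-2-yl)cyclobutyl 2-[bis(2,2,2-trifluoroethoxy)phosphoryl]propanoate (both epimers at the phosphorus-bearing carbon) | CC(C(=O)O[C@]1(c2cc(OC)c3c(OC)ccc(OC)c3c2OC)CCC1(C)C)P(=O)(OCC(F)(F)F)OCC(F)(F)F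
F6 | step 13 | (1R)-2,2-dimethyl-1-(1,4,5,8-tetraoxo-1,4,5,8-tetrahydronaphthalen-2-yl)cyclobutyl (2Z)-2-methylbut-2-enoate | C/C=C(/C)C(=O)O[C@]1(C2=CC(=O)C3=C(C(=O)C=CC3=O)C2=O)CCC1(C)C
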